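The route rests on disconnecting the C4a–C11a bond of the nine-membered carbocycle. In that ring the alkene carbon C4 sits on C4a and the oxygenated methylene C1 on the adjacent C11a, so C1–C11a–C4a–C4=C12 reads as a γ,δ-unsaturated acid once C1 is a carboxyl. A 13-membered lactone joining that carboxyl to a C12 carbinol next to a C4=C4a alkene is turned into its silyl ketene acetal; one [3,3] shift then contracts it to the nine-membered ring, sets C4a and C11a trans and makes C4=C12 with C13 cis to C3. In the precursor C3 is already an aldehyde acetal and O13 and O14 carry different silyl groups.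

Key step: step 18

Remark: locants C1–C15 are those of the target throughout (C1 OCH2; C3 acetal carbon; C4a and C11a ring fusion; C7 carbinol; C13 to C15 side chain). The first silylation of D-erythronolactone is assumed to take place at the hydroxyl next to the lactone carbonyl (the future O14).

Step 1
Reactants: 1 hex-5-yn-2-one; 2 ethynyltrimethylsilane
Product: 4 (3S)-3-methyl-1-(trimethylsilyl)hepta-1,6-diyn-3-ol, via methylzinc (trimethylsilyl)acetylide 3 (not isolated)
Conditions: Me2Zn, Cu(OTf)2 (10 mol %), chiral hydroxy-camphorsulfonamide ligand (10 mol %), toluene, 0 °C, threefold excess of 2; aq. NH4Cl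
Reagents that add atoms: none
Why: Catalytic enantioselective alkynylzinc addition to a methyl ketone, in which the chiral copper–zinc complex should distinguish the methyl from the methylene flank to set C7 as (S), while the silyl cap keeps the new C8≡C9 alkyne distinct from the free C4 alkyne.

Step 2
Reactants: 4 (3S)-3-methyl-1-(trimethylsilyl)hepta-1,6-diyn-3-ol
Product: 5 (3S)-3-methyl-3-(triethylsilyloxy)-1-(trimethylsilyl)hepta-1,6-diyne
Conditions: Et3SiOTf, 2,6-lutidine, CH2Cl2, −78 → 0 °C
Reagents that add atoms: triethylsilyl trifluoromethanesulfonate, CC[Si](CC)(CC)OS(=O)(=O)C(F)(F)F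
Why: Silylation of a tertiary propargylic alcohol with a silyl triflate and a hindered base is standard and leaves the terminal alkyne untouched.

Step 3
Reactants: 5 (3S)-3-methyl-3-(triethylsilyloxy)-1-(trimethylsilyl)hepta-1,6-diyne
Product: 7 (3S)-8,8-diethoxy-3-methyl-3-(triethylsilyloxy)-1-(trimethylsilyl)octa-1,6-diyne, via bromomagnesium acetylide 6 (not isolated)
Conditions: EtMgBr, THF, 45 °C; then HC(OEt)3, toluene, 85 °C
Reagents that add atoms: triethyl orthoformate, CCOC(OCC)OCC
Why: Bodroux–Chichibabin-type acetal synthesis, in which the alkynyl Grignard reagent formed at the only free alkyne C–H displaces ethoxide from the orthoformate and installs C3 at the aldehyde oxidation level.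

Step 4
Reactants: 7 (3S)-8,8-diethoxy-3-methyl-3-(triethylsilyloxy)-1-(trimethylsilyl)octa-1,6-diyne
Product: 8 (3S,6E)-8,8-diethoxy-3-methyl-7-(tributylstannyl)-3-(triethylsilyloxy)-1-(trimethylsilyl)oct-6-en-1-yne
Conditions: Bu3SnH (slow addition), PdCl2(PPh3)2 (3 mol %), THF, 0 °C
Reagents that add atoms: tributyltin hydride, CCCC[SnH](CCCC)CCCC
Why: Palladium-catalysed syn-hydrostannation, in which the electron-withdrawing acetal should direct tin to C4 and hydrogen to C4a on the same side (C5 cis to C3), while the silyl-capped alkyne next to quaternary C7 should react much more slowly.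

Step 5
Reactants: 8 (3S,6E)-8,8-diethoxy-3-methyl-7-(tributylstannyl)-3-(triethylsilyloxy)-1-(trimethylsilyl)oct-6-en-1-yne
Product: 9 (3S,6E)-8,8-diethoxy-7-iodo-3-methyl-3-(triethylsilyloxy)-1-(trimethylsilyl)oct-6-en-1-yne
Conditions: I2, NaHCO3, CH2Cl2, 0 °C
Reagents that add atoms: iodine, II
Why: Iododestannylation of an alkenylstannane proceeds by ipso substitution with retention of the alkene geometry.

Step 6
Reactants: 9 (3S,6E)-8,8-diethoxy-7-iodo-3-methyl-3-(triethylsilyloxy)-1-(trimethylsilyl)oct-6-en-1-yne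
Product: 10 (3S,6E)-8,8-diethoxy-7-iodo-3-methyl-3-(triethylsilyloxy)oct-6-en-1-yne
Conditions: K2CO3 (cat.), MeOH, 23 °C
Reagents that add atoms: none
Why: Base-catalysed methanolysis cleaves only the alkynyl C–Si bond, as the tertiary silyl ether, the acetal and the alkenyl iodide are inert to carbonate in methanol.

Step 7
Reactants: 11 3-chloro-2-(chloromethyl)prop-1-ene
Product: 12 methyl 3-(chloromethyl)but-3-enoate
Conditions: CO (5 atm), MeOH, Pd(OAc)2 (1 mol %), PPh3, i-Pr2NEt, THF, 40 °C, threefold excess of 11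
Reagents that add atoms: carbon monoxide, [C-]#[O+]; methanol, CO
Why: Palladium-catalysed alkoxycarbonylation of an allylic chloride through the allyl- and acylpalladium species gives the β,γ-unsaturated ester (C1 on C11a), and the excess of dichloride should suppress the second carbonylation.

Step 8
Reactants: 10 (3S,6E)-8,8-diethoxy-7-iodo-3-methyl-3-(triethylsilyloxy)oct-6-en-1-yne; 12 methyl 3-(chloromethyl)but-3-enoate
Product: 13 methyl (7S,10E)-12,12-diethoxy-11-iodo-7-methyl-3-methylidene-7-(triethylsilyloxy)dodec-10-en-5-ynoate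
Conditions: CuI (20 mol %), NaI, K2CO3, DMF, 23 °C
Reagents that add atoms: none
Why: Copper-mediated coupling of a terminal alkyne with an allylic halide forms C9–C10; because the two allyl termini are equivalent, direct and allylic displacement give the same skipped enyne, and the alkenyl iodide does not couple at room temperature.

Step 9
Reactants: 14 D-erythronolactone
Product: 15 (3R,4R)-3-(tert-butyldimethylsilyloxy)-4-hydroxyoxolan-2-one
Conditions: t-BuMe2SiCl (1.05 equiv), imidazole, DMF, −20 → 0 °C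
Reagents that add atoms: tert-butyldimethylsilyl chloride, CC(C)(C)[Si](C)(C)Cl
Why: Selective silylation is expected at the more acidic hydroxyl adjacent to the lactone carbonyl, which places the robust silyl group on the future O14.

Step 10
Reactants: 15 (3R,4R)-3-(tert-butyldimethylsilyloxy)-4-hydroxyoxolan-2-one
Product: 16 (3R,4R)-3-(tert-butyldimethylsilyloxy)-4-(triethylsilyloxy)oxolan-2-one
Conditions: Et3SiCl, imidazole, DMF, 0 °C
Reagents that add atoms: chlorotriethylsilane, CC[Si](Cl)(CC)CC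
Why: Routine silylation of the remaining secondary hydroxyl puts the acid-labile silyl group on the future O13 and blocks silyl migration in the next step.

Step 11
Reactants: 16 (3R,4R)-3-(tert-butyldimethylsilyloxy)-4-(triethylsilyloxy)oxolan-2-one
Product: 18 (2R,3R)-3-(tert-butyldimethylsilyloxy)-4-methyl-2-(triethylsilyloxy)pentane-1,4-diol, via hydroxy methyl ketone 17 (not isolated)
Conditions: MeMgBr (3 equiv), THF, −20 → 0 °C; cold aq. NH4Cl
Reagents that add atoms: methylmagnesium bromide, C[Mg]Br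
Why: Double Grignard addition to the lactone through the ring-opened methyl ketone builds the C15 dimethylcarbinol without touching C13 or C14.

Step 12
Reactants: 18 (2R,3R)-3-(tert-butyldimethylsilyloxy)-4-methyl-2-(triethylsilyloxy)pentane-1,4-diol
Product: 19 (2R,3R)-3-(tert-butyldimethylsilyloxy)-4-methyl-1,2,4-tris(triethylsilyloxy)pentane
Conditions: Et3SiOTf, 2,6-lutidine, CH2Cl2, −40 → 0 °C
Reagents that add atoms: triethylsilyl trifluoromethanesulfonate, CC[Si](CC)(CC)OS(=O)(=O)C(F)(F)F
Why: Silyl triflate silylates the primary and the tertiary hydroxyl alike, so the C15 oxygen cannot later close a lactol onto C12.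

Step 13
Reactants: 19 (2R,3R)-3-(tert-butyldimethylsilyloxy)-4-methyl-1,2,4-tris(triethylsilyloxy)pentane
Product: 21 (2S,3R)-3-(tert-butyldimethylsilyloxy)-4-methyl-2,4-bis(triethylsilyloxy)pentanal, via alkoxysulfonium chloride 20 (not isolated)
Conditions: (COCl)2, DMSO, CH2Cl2, −78 → −30 °C; then Et3N, −78 → 0 °C
Reagents that add atoms: none
Why: Swern oxidation with in-situ cleavage of the primary triethylsilyl ether, a known selectivity over secondary and tertiary silyl ethers, gives the C12 aldehyde directly.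

Step 14
Reactants: 13 methyl (7S,10E)-12,12-diethoxy-11-iodo-7-methyl-3-methylidene-7-(triethylsilyloxy)dodec-10-en-5-ynoate; 21 (2S,3R)-3-(tert-butyldimethylsilyloxy)-4-methyl-2,4-bis(triethylsilyloxy)pentanal
Product: 23 methyl (7S,10Z,12R,13R,14R)-14-(tert-butyldimethylsilyloxy)-11-(diethoxymethyl)-12-hydroxy-7,15-dimethyl-3-methylidene-7,13,15-tris(triethylsilyloxy)hexadec-10-en-5-ynoate, via alkenylchromium dichloride 22 (not isolated)
Conditions: CrCl2 (6 equiv), NiCl2 (1 mol %), DMSO–THF, 23 °C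
Reagents that add atoms: none
Why: Nozaki–Hiyama–Kishi coupling, in which the alkenyl iodide is transferred to trivalent chromium with retention of geometry and adds anti to the non-chelating C13 silyloxy group (Felkin–Anh control) to give the 12,13-anti (12R) carbinol, while ester, alkyne and acetal are tolerated.

Step 15
Reactants: 23 methyl (7S,10Z,12R,13R,14R)-14-(tert-butyldimethylsilyloxy)-11-(diethoxymethyl)-12-hydroxy-7,15-dimethyl-3-methylidene-7,13,15-tris(triethylsilyloxy)hexadec-10-en-5-ynoate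
Product: 24 methyl (5Z,7S,10Z,12R,13R,14R)-14-(tert-butyldimethylsilyloxy)-11-(diethoxymethyl)-12-hydroxy-7,15-dimethyl-3-methylidene-7,13,15-tris(triethylsilyloxy)hexadeca-5,10-dienoate
Conditions: H2 (1 atm), Pd/CaCO3 poisoned with Pb(OAc)2, quinoline, EtOAc, 23 °C
Reagents that add atoms: none
Why: Lindlar semihydrogenation delivers both hydrogens to the same side of the only alkyne and should stop at the (8Z)-alkene before the other alkenes react.

Step 16
Reactants: 24 methyl (5Z,7S,10Z,12R,13R,14R)-14-(tert-butyldimethylsilyloxy)-11-(diethoxymethyl)-12-hydroxy-7,15-dimethyl-3-methylidene-7,13,15-tris(triethylsilyloxy)hexadeca-5,10-dienoate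
Product: 26 (5Z,7S,10Z,12R,13R,14R)-14-(tert-butyldimethylsilyloxy)-11-(diethoxymethyl)-12-hydroxy-7,15-dimethyl-3-methylidene-7,13,15-tris(triethylsilyloxy)hexadeca-5,10-dienoic acid, via trimethylstannyl ester 25 (not isolated)
Conditions: Me3SnOH, 1,2-dichloroethane, 70 °C; then 0.01 M aq. KHSO4, 0 °C
Reagents that add atoms: trimethyltin hydroxide, C[Sn](C)(C)O
Why: Neutral ester cleavage with trimethyltin hydroxide avoids the alkoxide conditions that could move the C11 alkene into conjugation or shift the O13 silyl group to O12.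

Step 17
Reactants: 26 seco acid
Product: 28 13-membered lactone (12R) of seco acid 26 (C1 carbonyl on O12), via mixed anhydride 27 (not isolated)
Conditions: 2-methyl-6-nitrobenzoic anhydride, DMAP, CH2Cl2 (1 mM), 23 °C, slow addition of 26
Reagents that add atoms: none
Why: Shiina macrolactonisation, in which the acylpyridinium formed from the mixed anhydride is captured by the only free hydroxyl (O12) under high dilution, the (8Z)-alkene helps the chain to fold, and room temperature limits migration of the β,γ-alkene.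

Step 18
Reactants: 28 13-membered lactone (12R)
Product: 32 nine-membered ring acid (4aS,7S,11aR) having the (Z)-C4=C12 alkene, via lithium enolate 29 (not isolated), via silyl ketene acetal 30 (not isolated), via trimethylsilyl ester 31 (not isolated)
Conditions: LiN(i-Pr)2, THF–DMPU (4:1), −78 °C; Me3SiCl, −78 → 23 °C, then 60 °C; then MeOH–pH 5 buffer
Reagents that add atoms: none
Why: Deprotonation at C11a gives the lithium dienolate, O-silylation gives the silyl ketene acetal, and a concerted suprafacial [3,3] shift through a chair-like six-membered transition state (O12–C1–C11a over C4a–C4–C12) forms C4a–C11a while C12–O breaks, the Ireland–Claisen rearrangement. The closest known reaction type is the ester-enolate Claisen ring contraction of macrocyclic allylic lactones to carbocyclic alkenyl acids. The nine-membered ring closes by contraction of the 13-membered ring, the seven-atom tether C5–C11 bridging the two bond-forming carbons from pseudo-equatorial positions, so no end-to-end medium-ring cyclisation is required. C4a is set by chirality transfer from (12R) across the alkene in which C5 is trans to C12, with C13 pseudo-equatorial, which also puts C13 cis to C3 on the new C4=C12 bond; C11a is set by the ketene acetal geometry, C11 trans to the ring oxygen giving H4a and H11a trans. The step needs that ketene acetal geometry and a chair in place of a boat: the dipolar cosolvent steers enolisation to the geometry with C11 cis to the silyloxy group, the substituents on C1 and C4 clash in the boat, and C11a remains correctable because it is alpha to the C1 carbonyl.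

Step 19
Reactants: 32 nine-membered ring acid
Product: 33 C1 primary alcohol of 32
Conditions: LiAlH4, Et2O, 0 → 23 °C
Reagents that add atoms: none
Why: Hydride reduction of the carboxylic acid to the primary alcohol leaves silyl ethers, acetal and alkenes untouched and does not epimerise C11a, since the carboxylate forms first.

Step 20
Reactants: 33 C1 primary alcohol
Product: 35 tricyclic bis-acetal (3S) carrying triethylsilyl ethers at O7 plus O15 together with the tert-butyldimethylsilyl ether at O14, via C13 alcohol 34 (not isolated)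
Conditions: PPTS, CH2Cl2–MeOH (5:1), 0 → 23 °C; then PPTS, toluene, 5 Å molecular sieves, 23 °C
Reagents that add atoms: none
Why: Mild acid removes the secondary triethylsilyl group from O13 and exchanges both ethoxy groups of the C3 acetal for O1 and O13 (transacetalisation), so pyran and dihydrofuran close without any oxidation step; O14 stays silylated and cannot form the six-membered alternative, (3S) with O13 pseudo-equatorial is the thermodynamic acetal, and any loss of a tertiary silyl group converges in step 21.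

Step 21
Reactants: 35 tricyclic bis-acetal
Product: 36 tricyclic triol with the (8Z)-alkene (free hydroxyls at C7; C14; C15)
Conditions: Bu4NF, THF, 23 → 45 °C; aq. NH4Cl
Reagents that add atoms: none
Why: Fluoride-mediated desilylation removes all three remaining silyl ethers under non-acidic conditions that the allylic bis-acetal tolerates.

Step 22
Reactants: 36 tricyclic triol
Product: 37 target (3S,4aS,7S,8R,9R,11aR,13R,14R)
Conditions: VO(acac)2 (5 mol %), t-BuOOH, CH2Cl2, 0 → 23 °C
Reagents that add atoms: tert-butyl hydroperoxide, CC(C)(C)OO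
Why: Hydroxyl-directed epoxidation through the vanadate ester of the tertiary allylic C7 alcohol, where the hydroxyl (smaller than methyl) should lie close to the alkene plane to minimise allylic 1,3-strain and deliver oxygen to the adjacent outer face of the (8Z)-alkene, giving the epoxide cis to the hydroxyl; the exocyclic alkene has no directing group and C4=C12 is electron-poor.

Compound list
1 | hex-5-yn-2-one | CC(=O)CCC#C | starting material
2 | ethynyltrimethylsilane | C#C[Si](C)(C)C | starting material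
3 | methylzinc (trimethylsilyl)acetylide (not isolated) | C[Zn]C#C[Si](C)(C)C | intermediate
4 | (3S)-3-methyl-1-(trimethylsilyl)hepta-1,6-diyn-3-ol | C[Si](C)(C)C#C[C@@](C)(O)CCC#C | intermediate
5 | (3S)-3-methyl-3-(triethylsilyloxy)-1-(trimethylsilyl)hepta-1,6-diyne | C[Si](C)(C)C#C[C@@](C)(O[Si](CC)(CC)CC)CCC#C | intermediate
6 | bromomagnesium C4-acetylide of 5 (not isolated) | C[Si](C)(C)C#C[C@@](C)(O[Si](CC)(CC)CC)CCC#C[Mg]Br | intermediate
7 | (3S)-8,8-diethoxy-3-methyl-3-(triethylsilyloxy)-1-(trimethylsilyl)octa-1,6-diyne | C[Si](C)(C)C#C[C@@](C)(O[Si](CC)(CC)CC)CCC#CC(OCC)OCC | intermediate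
8 | (3S,6E)-8,8-diethoxy-3-methyl-7-(tributylstannyl)-3-(triethylsilyloxy)-1-(trimethylsilyl)oct-6-en-1-yne | C[Si](C)(C)C#C[C@@](C)(O[Si](CC)(CC)CC)CC/C=C(\C(OCC)OCC)/[Sn](CCCC)(CCCC)CCCC | intermediate
9 | (3S,6E)-8,8-diethoxy-7-iodo-3-methyl-3-(triethylsilyloxy)-1-(trimethylsilyl)oct-6-en-1-yne | C[Si](C)(C)C#C[C@@](C)(O[Si](CC)(CC)CC)CC/C=C(\C(OCC)OCC)/I | intermediate
10 | (3S,6E)-8,8-diethoxy-7-iodo-3-methyl-3-(triethylsilyloxy)oct-6-en-1-yne | C#C[C@@](C)(O[Si](CC)(CC)CC)CC/C=C(\C(OCC)OCC)/I | intermediate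
11 | 3-chloro-2-(chloromethyl)prop-1-ene | C=C(CCl)CCl | starting material
12 | methyl 3-(chloromethyl)but-3-enoate | COC(=O)CC(=C)CCl | intermediate
13 | methyl (7S,10E)-12,12-diethoxy-11-iodo-7-methyl-3-methylidene-7-(triethylsilyloxy)dodec-10-en-5-ynoate | COC(=O)CC(=C)CC#C[C@@](C)(O[Si](CC)(CC)CC)CC/C=C(\C(OCC)OCC)/I | intermediate
14 | D-erythronolactone, (3R,4R)-3,4-dihydroxyoxolan-2-one | C1[C@H]([C@@H](O)C(=O)O1)O | starting material
15 | (3R,4R)-3-(tert-butyldimethylsilyloxy)-4-hydroxyoxolan-2-one | C1[C@H]([C@@H](O[Si](C)(C)C(C)(C)C)C(=O)O1)O | intermediate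
16 | (3R,4R)-3-(tert-butyldimethylsilyloxy)-4-(triethylsilyloxy)oxolan-2-one | C1[C@H]([C@@H](O[Si](C)(C)C(C)(C)C)C(=O)O1)O[Si](CC)(CC)CC | intermediate
17 | (3R,4R)-3-(tert-butyldimethylsilyloxy)-5-hydroxy-4-(triethylsilyloxy)pentan-2-one, present as its bromomagnesium alkoxide (not isolated) | OC[C@H]([C@@H](O[Si](C)(C)C(C)(C)C)C(C)=O)O[Si](CC)(CC)CC | intermediate
18 | (2R,3R)-3-(tert-butyldimethylsilyloxy)-4-methyl-2-(triethylsilyloxy)pentane-1,4-diol | OC[C@H]([C@@H](O[Si](C)(C)C(C)(C)C)C(C)(C)O)O[Si](CC)(CC)CC | intermediate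
19 | (2R,3R)-3-(tert-butyldimethylsilyloxy)-4-methyl-1,2,4-tris(triethylsilyloxy)pentane | CC[Si](CC)(CC)OC[C@H]([C@@H](O[Si](C)(C)C(C)(C)C)C(C)(C)O[Si](CC)(CC)CC)O[Si](CC)(CC)CC | intermediate
20 | dimethyl(alkoxy)sulfonium chloride at O12 of 19 after loss of the primary silyl group (not isolated) | C[S+](C)OC[C@H]([C@@H](O[Si](C)(C)C(C)(C)C)C(C)(C)O[Si](CC)(CC)CC)O[Si](CC)(CC)CC.[Cl-] | intermediate
21 | (2S,3R)-3-(tert-butyldimethylsilyloxy)-4-methyl-2,4-bis(triethylsilyloxy)pentanal (C12 aldehyde) | O=C[C@H]([C@@H](O[Si](C)(C)C(C)(C)C)C(C)(C)O[Si](CC)(CC)CC)O[Si](CC)(CC)CC | intermediate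
22 | C4-alkenylchromium dichloride derived from 13 (not isolated) | COC(=O)CC(=C)CC#C[C@@](C)(O[Si](CC)(CC)CC)CC/C=C(\C(OCC)OCC)/[Cr](Cl)Cl | intermediate
23 | methyl (7S,10Z,12R,13R,14R)-14-(tert-butyldimethylsilyloxy)-11-(diethoxymethyl)-12-hydroxy-7,15-dimethyl-3-methylidene-7,13,15-tris(triethylsilyloxy)hexadec-10-en-5-ynoate | COC(=O)CC(=C)CC#C[C@@](C)(O[Si](CC)(CC)CC)CC/C=C(\C(OCC)OCC)/[C@@H](O)[C@H]([C@@H](O[Si](C)(C)C(C)(C)C)C(C)(C)O[Si](CC)(CC)CC)O[Si](CC)(CC)CC | intermediate
24 | methyl (5Z,7S,10Z,12R,13R,14R)-14-(tert-butyldimethylsilyloxy)-11-(diethoxymethyl)-12-hydroxy-7,15-dimethyl-3-methylidene-7,13,15-tris(triethylsilyloxy)hexadeca-5,10-dienoate | COC(=O)CC(=C)C/C=C\[C@@](C)(O[Si](CC)(CC)CC)CC/C=C(\C(OCC)OCC)/[C@@H](O)[C@H]([C@@H](O[Si](C)(C)C(C)(C)C)C(C)(C)O[Si](CC)(CC)CC)O[Si](CC)(CC)CC | intermediate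
25 | trimethylstannyl ester of 26 (not isolated) | C[Sn](C)(C)OC(=O)CC(=C)C/C=C\[C@@](C)(O[Si](CC)(CC)CC)CC/C=C(\C(OCC)OCC)/[C@@H](O)[C@H]([C@@H](O[Si](C)(C)C(C)(C)C)C(C)(C)O[Si](CC)(CC)CC)O[Si](CC)(CC)CC | intermediate
26 | (5Z,7S,10Z,12R,13R,14R)-14-(tert-butyldimethylsilyloxy)-11-(diethoxymethyl)-12-hydroxy-7,15-dimethyl-3-methylidene-7,13,15-tris(triethylsilyloxy)hexadeca-5,10-dienoic acid (seco acid) | OC(=O)CC(=C)C/C=C\[C@@](C)(O[Si](CC)(CC)CC)CC/C=C(\C(OCC)OCC)/[C@@H](O)[C@H]([C@@H](O[Si](C)(C)C(C)(C)C)C(C)(C)O[Si](CC)(CC)CC)O[Si](CC)(CC)CC | intermediate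
27 | mixed anhydride of 26 and 2-methyl-6-nitrobenzoic acid (not isolated) | Cc1cccc([N+](=O)[O-])c1C(=O)OC(=O)CC(=C)C/C=C\[C@@](C)(O[Si](CC)(CC)CC)CC/C=C(\C(OCC)OCC)/[C@@H](O)[C@H]([C@@H](O[Si](C)(C)C(C)(C)C)C(C)(C)O[Si](CC)(CC)CC)O[Si](CC)(CC)CC | intermediate
28 | 13-membered lactone of 26: C1 acyl on O12, (12R), C5 trans to C12 on C4=C4a, (8Z), C3 as diethyl acetal, Et3Si on O7, O13 and O15, t-BuMe2Si on O14 (precursor of the key step) | O=C1CC(=C)C/C=C\[C@@](C)(O[Si](CC)(CC)CC)CC/C=C(\C(OCC)OCC)/[C@@H](O1)[C@H]([C@@H](O[Si](C)(C)C(C)(C)C)C(C)(C)O[Si](CC)(CC)CC)O[Si](CC)(CC)CC | intermediate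
29 | lithium enolate of 28, C11a=C1 with C11 cis to OLi (not isolated) | [Li]O/C1=C\C(=C)C/C=C\[C@@](C)(O[Si](CC)(CC)CC)CC/C=C(\C(OCC)OCC)/[C@@H](O1)[C@H]([C@@H](O[Si](C)(C)C(C)(C)C)C(C)(C)O[Si](CC)(CC)CC)O[Si](CC)(CC)CC | intermediate
30 | trimethylsilyl ketene acetal of 28, C11 cis to OSiMe3 and trans to the ring oxygen (not isolated) | C[Si](C)(C)O/C1=C\C(=C)C/C=C\[C@@](C)(O[Si](CC)(CC)CC)CC/C=C(\C(OCC)OCC)/[C@@H](O1)[C@H]([C@@H](O[Si](C)(C)C(C)(C)C)C(C)(C)O[Si](CC)(CC)CC)O[Si](CC)(CC)CC | intermediate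
31 | trimethylsilyl ester of 32 (not isolated) | C=C1C/C=C\[C@@](C)(O[Si](CC)(CC)CC)CC[C@H](/C(C(OCC)OCC)=C/[C@H]([C@@H](O[Si](C)(C)C(C)(C)C)C(C)(C)O[Si](CC)(CC)CC)O[Si](CC)(CC)CC)[C@H]1C(=O)O[Si](C)(C)C | intermediate
32 | nine-membered ring acid: C11a (R) bears CO2H; C4a (S) bears the (Z)-C4(=C12H)–CH(OEt)2 unit with C13 (R) OSiEt3, C14 (R) OSi(t-Bu)Me2, C15 OSiEt3; C7 (S) methyl and OSiEt3; (8Z)-alkene; C11 exocyclic methylene (product of the key step) | C=C1C/C=C\[C@@](C)(O[Si](CC)(CC)CC)CC[C@H](/C(C(OCC)OCC)=C/[C@H]([C@@H](O[Si](C)(C)C(C)(C)C)C(C)(C)O[Si](CC)(CC)CC)O[Si](CC)(CC)CC)[C@H]1C(=O)O | intermediate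
33 | C1 primary alcohol corresponding to 32 | C=C1C/C=C\[C@@](C)(O[Si](CC)(CC)CC)CC[C@H](/C(C(OCC)OCC)=C/[C@H]([C@@H](O[Si](C)(C)C(C)(C)C)C(C)(C)O[Si](CC)(CC)CC)O[Si](CC)(CC)CC)[C@H]1CO | intermediate
34 | C1,C13-diol after loss of the O13 silyl group, C3 still diethyl acetal (not isolated) | C=C1C/C=C\[C@@](C)(O[Si](CC)(CC)CC)CC[C@H](/C(C(OCC)OCC)=C/[C@H]([C@@H](O[Si](C)(C)C(C)(C)C)C(C)(C)O[Si](CC)(CC)CC)O)[C@H]1CO | intermediate
35 | tricyclic bis-acetal (3S,4aS,7S,11aR,13R,14R): pyran C3–O–C1 and 2,5-dihydrofuran C3–O–C13; Et3Si on O7 and O15, t-BuMe2Si on O14; (8Z)-alkene | C=C1C/C=C\[C@@](C)(O[Si](CC)(CC)CC)CC[C@@H]2C3=C[C@H]([C@@H](O[Si](C)(C)C(C)(C)C)C(C)(C)O[Si](CC)(CC)CC)O[C@@H]3OC[C@@H]12 | intermediate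
36 | tricyclic triol (3S,4aS,7S,11aR,13R,14R) with (8Z)-alkene | C=C1C/C=C\[C@@](C)(O)CC[C@@H]2C3=C[C@H]([C@@H](O)C(C)(C)O)O[C@@H]3OC[C@@H]12 | intermediate
37 | target, (3S,4aS,7S,8R,9R,11aR,13R,14R) 8,9-epoxide | C=C1C[C@H]2O[C@H]2[C@@](C)(O)CC[C@@H]2C3=C[C@H]([C@@H](O)C(C)(C)O)O[C@@H]3OC[C@@H]12 | target

Total step count: 22 steps. Longest linear sequence: 16 steps (steps 1–6, 8 and 14–22); steps 7 and 9–13 are convergent branches.

Steps most likely to fail

Step 18. Enolisation inside the macrocycle may give the ketene acetal with C11 cis to the ring oxygen, or the shift may pass through a boat, so that C11a forms with the wrong configuration. The fallback replaces kinetic control by thermodynamic control. It sets out from 28: the same rearrangement is run and the acid with cis H4a/H11a, the C11a epimer F1, is accepted. Me3SiCHN2 in toluene–MeOH converts it into methyl ester F2. NaOMe in MeOH at 0 → 23 °C should then equilibrate C11a through the ester enolate to the trans ester F3, in which both ring substituents are pseudo-equatorial; the alkene should stay exocyclic, since conjugation would need a tetrasubstituted endocyclic alkene in the nine-membered ring. LiAlH4 reduction of F3 gives alcohol 33, where the route is rejoined.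

Step 1. Discrimination between the methyl and the unbranched methylene flank of the ketone may be poor, and the free alkyne of 1 may be zincated in competition. The fallback replaces asymmetric catalysis by resolution and sets out from 1 and 2. LiC≡CSiMe3 (from 2 and n-BuLi) is added to 1 in the presence of CeCl3 in THF at −78 °C to give the racemic alcohol F4. Preparative chromatography on an amylose tris(3,5-dimethylphenylcarbamate) stationary phase separates the enantiomers, and the (S)-enantiomer is 4.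

Step 4. Tin may be delivered in part to C4a instead of C4, or the silyl-capped alkyne may also be hydrostannated. The fallback moves the hydrostannation to an ynoate, where tin goes reliably to the carbon alpha to the ester, and sets out from 5. n-BuLi followed by ClCO2Me gives the ynoate F5. Bu3SnH with Pd(PPh3)4 gives the alpha-stannyl enoate F6 by syn addition. i-Bu2AlH at −78 °C reduces it to the stannyl allylic alcohol F7, and MnO2 oxidises this to the stannyl enal F8. HC(OEt)3 with EtOH and PPTS converts F8 into the diethyl acetal, which is stannane 8, where the route is rejoined.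

Further compounds
F1 | step 18 | (4aS,11aS)-epimer of acid 32 (H4a and H11a cis) | C=C1C/C=C\[C@@](C)(O[Si](CC)(CC)CC)CC[C@H](/C(C(OCC)OCC)=C/[C@H]([C@@H](O[Si](C)(C)C(C)(C)C)C(C)(C)O[Si](CC)(CC)CC)O[Si](CC)(CC)CC)[C@@H]1C(=O)O
F2 | step 18 | methyl ester of F1 | C=C1C/C=C\[C@@](C)(O[Si](CC)(CC)CC)CC[C@H](/C(C(OCC)OCC)=C/[C@H]([C@@H](O[Si](C)(C)C(C)(C)C)C(C)(C)O[Si](CC)(CC)CC)O[Si](CC)(CC)CC)[C@@H]1C(=O)OC
F3 | step 18 | methyl ester of 32, (4aS,11aR), after epimerisation | C=C1C/C=C\[C@@](C)(O[Si](CC)(CC)CC)CC[C@H](/C(C(OCC)OCC)=C/[C@H]([C@@H](O[Si](C)(C)C(C)(C)C)C(C)(C)O[Si](CC)(CC)CC)O[Si](CC)(CC)CC)[C@H]1C(=O)OC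
F4 | step 1 | racemic 3-methyl-1-(trimethylsilyl)hepta-1,6-diyn-3-ol | C[Si](C)(C)C#CC(C)(O)CCC#C
F5 | step 4 | methyl (6S)-6-methyl-6-(triethylsilyloxy)-8-(trimethylsilyl)octa-2,7-diynoate | C[Si](C)(C)C#C[C@@](C)(O[Si](CC)(CC)CC)CCC#CC(=O)OC
F6 | step 4 | methyl (2E,6S)-6-methyl-2-(tributylstannyl)-6-(triethylsilyloxy)-8-(trimethylsilyl)oct-2-en-7-ynoate | C[Si](C)(C)C#C[C@@](C)(O[Si](CC)(CC)CC)CC/C=C(\C(=O)OC)/[Sn](CCCC)(CCCC)CCCC
F7 | step 4 | (2E,6S)-6-methyl-2-(tributylstannyl)-6-(triethylsilyloxy)-8-(trimethylsilyl)oct-2-en-7-yn-1-ol | C[Si](C)(C)C#C[C@@](C)(O[Si](CC)(CC)CC)CC/C=C(\CO)/[Sn](CCCC)(CCCC)CCCC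
F8 | step 4 | (2E,6S)-6-methyl-2-(tributylstannyl)-6-(triethylsilyloxy)-8-(trimethylsilyl)oct-2-en-7-ynal | C[Si](C)(C)C#C[C@@](C)(O[Si](CC)(CC)CC)CC/C=C(\C=O)/[Sn](CCCC)(CCCC)CCCC
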